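In a one-step world every substrate lost is one product, and Sunday's last reading fits that picture: 87.1 % of substrate beside 12.9 % of product at 15.0 h.

| flask | substrate | reagent | scavenger | free catalyst | remark | time |
|---|---|---|---|---|---|---|
| Sunday's | 0.33 M | 0.95 equiv (fed, over 25 h) | 0.50 equiv | 1.5 mol% | run made earlier; the fed solution adds 0.25 times the starting volume |  |
| south-east | 0.33 M | 0.950 equiv (fed, over 25 h) | 0.500 equiv | 1 mol% | the fed solution adds 0.25 times the starting volume | 2.0 d |
| south | 0.33 M | 0.950 equiv (fed, over 25 h) | 1.00 equiv | 1 mol% | the fed solution adds 0.25 times the starting volume | 2.0 d |
| west | 0.33 M | 0.950 equiv (fed, over 25 h) | 2.00 equiv | 1 mol% | the fed solution adds 0.25 times the starting volume | 2.0 d |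

Sunday's run (percent of the substrate charged)

| time / h | substrate / % | product / % |
|---|---|---|
| 0.833 | 97.3 | 1.0 |
| 2.50 | 95.9 | 0 |
| 5.00 | 97.5 | 2.2 |
| 8.00 | 93.8 | 4.4 |
| 10.0 | 90.8 | 7.0 |
| 12.0 | 91.5 | 9.0 |
| 15.0 | 87.1 | 12.9 |

(each reading ± 1 percentage point)

- every charge counts on the volume at the start, and the solution that is fed holds the whole dose
- the numbers in the tables scatter by 1 percentage point (one standard deviation)
- no earlier run changes the charge of free catalyst; that part of a forecast is a guess
- no earlier run changes the charge of scavenger; that part of a forecast is a guess

1. part of the substrate that has reacted at the end, south-east
2. part of the substrate that has reacted at the end, south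
3. part of the substrate that has reacted at the end, west
4. what raising the equivalents of scavenger from its lowest to its highest value here does to the part of the substrate that has reacted (changes below 5 percentage points count as none) (no change / it rises / it falls)

South-east looks nearly the same as Sunday's run, with the same dose, feed and scavenger, but it has 1 mol% of free catalyst against 1.5 mol%. I divided the rate in one flask by the rate in the other at equal composition, so time dropped out and the ratio of loadings was left, 0.667, on the untested guess of first order in catalyst. Product grew roughly as the square of time while reagent accumulated, so Sunday's reading, scaled to south-east's loading, gave me a constant of 0.0201 /h in fractions of the charge. Ignoring dilution during the feed, that put 23.9 % reacted in south-east when the feed ended. Treating substrate and reagent as equal and diluted afterwards, second-order decay then gave me 37.9 % at 2.0 d.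

For the scavenger I assumed that one goes per substrate reacted. Scavenger loss divided by substrate loss is then one at every moment, and time drops out again. South-east's figure came to 1.32: this is the scavenger cover, the scavenger charged over the substrate reacted by the end. Above one, the scavenger lasts up to the time of reading, and on this assumption the share of its charge left then is one minus the inverse of the cover, here 24.2 %. South-east has the thinnest cover, and it stays above one, with 2.64 for south and 5.28 for west, so I expected no shortage by 2.0 d and no change.

The forecast gave 38 %, 38 % and 38 % with no change, adding of the scavenger “this is a guess”. The flasks gave 36.9 %, 36.9 % and 36.9 %, which is no change, the change being 0.058 percentage points.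

    substrate + free catalyst ⇌ catalyst intermediate A (K = 1.20 /M, k = 22.5 /M/h)
    catalyst intermediate A → catalyst intermediate B (k = 24.9 /h)
    reagent + catalyst intermediate B ⇌ catalyst intermediate C (K = 240 /M, k = 16.4 /M/h)
    catalyst intermediate C ⇌ released group + catalyst intermediate D (K = 0.799 M, k = 2.75 /h)
    catalyst intermediate D → free catalyst + product (k = 20.3 /h)
    reagent + released group ⇌ idle adduct, settled at all times (K = 2.50 /M)
    scavenger + released group → scavenged by-product (k = 9.33 /M/h)

In south-east the released group stood at 0.575 % of the equilibrium constant of its return to catalyst intermediate C at 2.00 d, and that return makes no difference to the reacted part. South-east's cover on its real reacted part was 1.36, which leaves 26.2 % of the scavenger, and the flask held 32 %. South read at 3.00 d had reacted 53.2 %, so its cover of 1.88 leaves 46.8 %, and it held 48 %.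

All runs stem from a simulated flask on assumed constants, noise included.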